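The earlier runs and the new flask are simulated with made-up constants.

- Monday's: left-handed substrate 20 mM; right-handed substrate 20 mM; partner 120 mM; run made earlier
- flask: left-handed substrate 20 mM; partner 60.0 mM; right-handed substrate 20 mM; time 25 h

Monday's run (percent of the left-handed substrate and right-handed substrate together charged)

| time / h | left-handed product / % | right-handed product / % | left-handed substrate / % |
|---|---|---|---|
| 0.417 | 1.0 | 0 | 47.6 |
| 0.833 | 5.0 | 0 | 43.4 |
| 1.33 | 7.5 | 0.8 | 41.0 |
| 2.50 | 12.0 | 1.2 | 34.4 |
| 5.00 | 19.4 | 3.1 | 24.5 |

(standard deviation of a reading: 1 percentage point)

- partner is single-handed; left-handed substrate and right-handed substrate are mirror images of each other, charged as a racemate, each of them at the stated concentration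
- the handed part of partner does not stay in what it makes, so the products of the two hands are mirror images too

* concentration of left-handed product at 25 h, in mM
* concentration of right-handed product at 25 h, in mM

- On Monday, left-handed substrate falls from 50.0% to 24.5% in 5.00 h. Partner stands in excess there, 120 mM against 40.0 mM of both substrates, so you read a pseudo-first-order constant of 0.143 h⁻¹.
- Now take the main step by itself in the new flask, with [partner] held at its charge. The constant follows [partner], so it is half of Monday's, and 25 h gives 16.6 mM of left-handed product.
- Add one process. Monday's balance does not close: 19.4% of product stands against 26 percentage points of substrate lost, a share of 76.1%.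
- Suppose the side path needs no partner, and take Monday's [partner] at its charge. The crossover level, the [partner] at which left-handed substrate goes equally fast to product and to the side path, is then 37.7 mM. This is a reading, with 1 point of scatter on each value.
- The product share is [partner] over [partner] plus the crossover level. At 60.0 mM that is 61.4%, and the total constant is 0.0884 h⁻¹. So your left-handed product is 10.9 mM.
- Add the rest. Summed over Monday's readings, left-handed product is 44.9% and right-handed product 5.10%. That ratio of 8.80 is a rough stand-in for the selectivity factor, and it gives 1.24 mM of right-handed product. Monday shows no [partner], so you leave its fall out.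
- The forecast says 12.1 mM of left-handed product and 2.4 mM of right-handed product. It keeps the share at 0.77 because “this fraction holds steady”, and there you differ.
- The flask gives 11.1 mM and 1.19 mM. The forecast's right-handed product is twice that.

    partner + right-handed substrate → right-handed product (k = 0.00130 M⁻¹ min⁻¹)
    left-handed substrate ⇌ achiral form (K = 1.00, k = 6.30 × 10⁻⁴ min⁻¹)
    achiral form → waste (k = 2.80 × 10⁻⁵ min⁻¹)
    partner + left-handed substrate → left-handed product (k = 0.0170 M⁻¹ min⁻¹)
    right-handed substrate ⇌ achiral form (K = 1.00, k = 6.30 × 10⁻⁴ min⁻¹)
    partner → decomposed reagent (k = 3.40 × 10⁻⁴ min⁻¹)

- At 25.0 h this flask holds 27.2 mM of partner, 0.720 of the crossover level, and left-handed substrate goes to left-handed product at 0.73 of its forward rate to achiral form. In the neighbour flask read at 60.0 h, [partner] is down to 10.4 mM, or 0.277 of the crossover level, and left-handed product stands at 14.8 mM.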